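**Retrosynthetic overview**

- Feature: ring A is numbered C1′ to C6′ (C1′ carries the CH2 bridge to C5 of the isocoumarin, C2′ OMe, C4′ OH, C6′ CH2OMe). The benzylic carbons on the neighbours C1′ and C6′ can be joined through one oxygen, which gives a 1-aryl-1,3-dihydroisobenzofuran with a doubly benzylic C1–O bond.
- Key disconnection: retro-(2+2+2) of that phthalan arene into a propargyl ether 1,6-diyne (C5′, C6′, C1′, C2′, with C2′ as a methoxyalkyne carbon) and ethynylboronic ester (C3′, C4′). Forward, it forms C1′–C6′, C2′–C3′ and C4′–C5′ and closes ring A together with the five-membered ether ring.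
- Diyne: the C5 aldehyde of 6-benzyloxy-8-methoxy-3-methylisocoumarin takes up lithium methoxyacetylide, then the carbinol is O-propargylated. The aldehyde comes from the 5-bromide by reductive carbonylation, and the bromo-isocoumarin from methyl orsellinate (O-differentiation, bromination, lateral lithiation/acylation, enol lactonization).
- After the key step: reductive cleavage of C1–O (gives the bridge CH2 and the CH2OH arm on C6′), O-methylation, boron to OH at C4′, debenzylation.
- Ring order: the benzo ring of the isocoumarin is bought; pyranone ring (step 5); ring A with the ether ring (step 9); ether ring reopened (step 10).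

Key step: step 9

Remark: the target has no stereocentre. The carbinol centre made in step 7 is racemic, is carried through the key step and is removed in step 10, so the SMILES of 11, 13 and 15 show one enantiomer of a racemate.

**Route**

Step 1
Reactants: 1 methyl orsellinate (methyl 2,4-dihydroxy-6-methylbenzoate)
Product: 2 methyl 4-(benzyloxy)-2-hydroxy-6-methylbenzoate
Conditions: BnBr (1.05 equiv), K2CO3, acetone, reflux
Reagents that add atoms: benzyl bromide, BrCc1ccccc1
Why: Williamson etherification in which the 2-OH, held in a hydrogen bond to the ester carbonyl, stays unreactive, so only the 4-OH should be benzylated.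

Step 2
Reactants: 2 methyl 4-(benzyloxy)-2-hydroxy-6-methylbenzoate
Product: 3 methyl 4-(benzyloxy)-2-methoxy-6-methylbenzoate
Conditions: MeI (excess), K2CO3, DMF, 60 °C
Reagents that add atoms: iodomethane, CI
Why: Williamson O-methylation of the remaining chelated phenol under more forcing carbonate conditions, which fixes the later C8 methoxy group against the C6 benzyl ether.

Step 3
Reactants: 3 methyl 4-(benzyloxy)-2-methoxy-6-methylbenzoate
Product: 4 methyl 4-(benzyloxy)-3-bromo-6-methoxy-2-methylbenzoate
Conditions: NBS (1.05 equiv), MeCN, 0 °C to rt, dark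
Reagents that add atoms: N-bromosuccinimide, O=C1CCC(=O)N1Br
Why: Electrophilic aromatic bromination should go to the position para to the methoxy and ortho to the benzyloxy group, next to the methyl group, because the only other free position lies between two alkoxy groups and is the more crowded one.

Step 4
Reactants: 4 methyl 4-(benzyloxy)-3-bromo-6-methoxy-2-methylbenzoate; 5 N-methoxy-N-methylacetamide
Product: 6 methyl 4-(benzyloxy)-3-bromo-6-methoxy-2-(2-oxopropyl)benzoate
Conditions: LiN(iPr)2 (LDA, commercial solution, 2 equiv), THF, −78 °C; then 5, −78 to −40 °C; H2O quench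
Reagents that add atoms: none
Why: Lateral (benzylic) lithiation of the ortho-toluate gives a dienolate-type anion that is acylated by the N-methoxy-N-methyl amide through a chelated tetrahedral intermediate (Weinreb ketone synthesis), so the ketone is released only on quench, and the bromide, which has no ortho hydrogen, is inert to the amide base.

Step 5
Reactants: 6 methyl 4-(benzyloxy)-3-bromo-6-methoxy-2-(2-oxopropyl)benzoate
Product: 7 6-(benzyloxy)-5-bromo-8-methoxy-3-methyl-1H-isochromen-1-one
Conditions: p-TsOH·H2O (10 mol %), toluene, reflux, 4 Å molecular sieves (removal of MeOH)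
Reagents that add atoms: none
Why: Acid-catalysed enol lactonization, in which the conjugated enol of the benzyl ketone attacks the neighbouring ester in a six-membered transesterification and loss of methanol drives formation of the 3-methylisocoumarin.

Step 6
Reactants: 7 6-(benzyloxy)-5-bromo-8-methoxy-3-methyl-1H-isochromen-1-one
Product: 8 6-(benzyloxy)-8-methoxy-3-methyl-1-oxo-1H-isochromene-5-carbaldehyde
Conditions: Pd(OAc)2 (cat.), n-BuP(1-adamantyl)2 (cat.), TMEDA (1.1 equiv), CO/H2 (1:1, 5 bar), toluene, 100 °C
Reagents that add atoms: carbon monoxide, [C-]#[O+]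
Why: Palladium-catalysed reductive carbonylation (formylation) of an aryl bromide, in which oxidative addition, CO insertion and hydrogenolysis of the acylpalladium give the aldehyde; the bulky electron-rich phosphine serves the di-ortho-substituted bromide, and the homogeneous catalyst leaves the lactone and the benzyl ether alone.

Step 7
Reactants: 8 6-(benzyloxy)-8-methoxy-3-methyl-1-oxo-1H-isochromene-5-carbaldehyde; 9 chloroacetaldehyde dimethyl acetal
Product: 11 6-(benzyloxy)-5-[(1RS)-1-hydroxy-3-methoxyprop-2-yn-1-yl]-8-methoxy-3-methyl-1H-isochromen-1-one, via lithium methoxyacetylide 10 (not isolated)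
Conditions: 9 (2 equiv), LiNEt2 (6 equiv, from Et2NH and n-BuLi), THF, 0 °C; then 8, −78 °C; H2O quench at −78 °C; Et3N-deactivated silica
Reagents that add atoms: none
Why: Elimination of methanol and HCl from the chloroacetal followed by deprotonation gives the lithium alkoxyacetylide, which adds 1,2 to the aldehyde (acetylide addition to a carbonyl) much faster than to the lactone at −78 °C; the new carbinol centre forms without control (racemic), which is of no consequence because step 10 removes it.

Step 8
Reactants: 11 6-(benzyloxy)-5-[(1RS)-1-hydroxy-3-methoxyprop-2-yn-1-yl]-8-methoxy-3-methyl-1H-isochromen-1-one; 12 propargyl bromide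
Product: 13 6-(benzyloxy)-8-methoxy-5-[(1RS)-3-methoxy-1-(prop-2-yn-1-yloxy)prop-2-yn-1-yl]-3-methyl-1H-isochromen-1-one
Conditions: NaH (1.3 equiv), 12 (1.5 equiv), Bu4NI (cat.), THF, 0 °C to rt; Et3N-buffered work-up
Reagents that add atoms: none
Why: Williamson ether synthesis with the reactive propargylic bromide under strictly non-acidic conditions, which the acid-labile alkoxyalkynyl carbinol should tolerate, with the stereocentre untouched.

Step 9
Reactants: 13 6-(benzyloxy)-8-methoxy-5-[(1RS)-3-methoxy-1-(prop-2-yn-1-yloxy)prop-2-yn-1-yl]-3-methyl-1H-isochromen-1-one; 14 ethynylboronic acid pinacol ester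
Product: 15 6-(benzyloxy)-8-methoxy-5-[(1RS)-7-methoxy-5-(4,4,5,5-tetramethyl-1,3,2-dioxaborolan-2-yl)-1,3-dihydro-2-benzofuran-1-yl]-3-methyl-1H-isochromen-1-one
Conditions: Cp*RuCl(cod) [chloro(1,5-cyclooctadiene)(pentamethylcyclopentadienyl)ruthenium] (5–10 mol %), 14 (3 equiv), ClCH2CH2Cl, rt, slow addition of 13, argon
Reagents that add atoms: none
Why: Loss of cyclooctadiene frees the Cp*RuCl fragment, which binds both alkynes of 13 and couples them oxidatively (C1′–C6′) to a bicyclic ruthenacyclopentadiene that already holds the five-membered ether ring, after which 14 inserts and reductive elimination forms C2′–C3′ and C4′–C5′ and releases the arene. The closest known reaction is the Cp*RuCl(cod)-catalysed (2+2+2) cycloaddition of unsymmetrical 1,6-diynes with terminal alkynes and alkynylboronates, and heteroatom-substituted alkynes such as ynol ethers and ynamides have served as partners in metal-catalysed alkyne cyclotrimerization. The dihydrofuran ring closes in the oxidative cyclization of the tethered diyne on ruthenium, and benzene ring A closes by insertion of the third alkyne followed by reductive elimination. No new stereocentre is formed, and the carbinol centre of 13 becomes C1 of the phthalan unchanged (racemic). The step needs cross- over self-cyclotrimerization, which slow addition of 13 to an excess of 14 should secure. It also needs boron at C4′, meta to the C2′ methoxy group, which should follow because the terminal alkyne inserts with its substituent turned away from the substituted (methoxy-bearing, branched) end of the metallacycle, while the neutral catalyst at room temperature should not ionize the propargylic C–O bond.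

Step 10
Reactants: 15 6-(benzyloxy)-8-methoxy-5-[(1RS)-7-methoxy-5-(4,4,5,5-tetramethyl-1,3,2-dioxaborolan-2-yl)-1,3-dihydro-2-benzofuran-1-yl]-3-methyl-1H-isochromen-1-one
Product: 16 6-(benzyloxy)-5-{[2-(hydroxymethyl)-6-methoxy-4-(4,4,5,5-tetramethyl-1,3,2-dioxaborolan-2-yl)phenyl]methyl}-8-methoxy-3-methyl-1H-isochromen-1-one
Conditions: Et3SiH (5 equiv), BF3·OEt2 (2 equiv), CH2Cl2, −78 to −20 °C; aq NaHCO3
Reagents that add atoms: none
Why: Ionic hydrogenation, in which BF3 coordinates the ring oxygen, the C1–O bond flanked by two oxygen-substituted aryl rings ionizes to a diarylmethyl cation and Et3SiH delivers hydride; this gives the CH2 bridge, removes the stereocentre and frees the hydroxymethyl arm on C6′, while the primary benzylic C3–O bond, which has only meta donors, should not ionize.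

Step 11
Reactants: 16 6-(benzyloxy)-5-{[2-(hydroxymethyl)-6-methoxy-4-(4,4,5,5-tetramethyl-1,3,2-dioxaborolan-2-yl)phenyl]methyl}-8-methoxy-3-methyl-1H-isochromen-1-one
Product: 17 6-(benzyloxy)-8-methoxy-5-{[2-methoxy-6-(methoxymethyl)-4-(4,4,5,5-tetramethyl-1,3,2-dioxaborolan-2-yl)phenyl]methyl}-3-methyl-1H-isochromen-1-one
Conditions: Me3OBF4 (2 equiv), 1,8-bis(dimethylamino)naphthalene (2.5 equiv), CH2Cl2, 0 °C to rt
Reagents that add atoms: trimethyloxonium tetrafluoroborate, C[O+](C)C.F[B-](F)(F)F
Why: O-Methylation of a primary alcohol with a trialkyloxonium salt and a hindered non-nucleophilic base, conditions that should spare the lactone, the boronic ester and the aryl ethers where a strongly basic Williamson protocol might not.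

Step 12
Reactants: 17 6-(benzyloxy)-8-methoxy-5-{[2-methoxy-6-(methoxymethyl)-4-(4,4,5,5-tetramethyl-1,3,2-dioxaborolan-2-yl)phenyl]methyl}-3-methyl-1H-isochromen-1-one
Product: 18 6-(benzyloxy)-5-{[4-hydroxy-2-methoxy-6-(methoxymethyl)phenyl]methyl}-8-methoxy-3-methyl-1H-isochromen-1-one
Conditions: 30% H2O2, NaHCO3, THF/H2O, 0 °C to rt
Reagents that add atoms: hydrogen peroxide, OO
Why: Oxidative ipso-hydroxylation of an arylboronic ester, in which hydroperoxide adds to boron, the aryl group migrates from boron to oxygen and the borate hydrolyses to the C4′ phenol in a near-neutral buffer that should keep the lactone closed.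

Step 13
Reactants: 18 6-(benzyloxy)-5-{[4-hydroxy-2-methoxy-6-(methoxymethyl)phenyl]methyl}-8-methoxy-3-methyl-1H-isochromen-1-one
Product: 19 6-hydroxy-5-{[4-hydroxy-2-methoxy-6-(methoxymethyl)phenyl]methyl}-8-methoxy-3-methyl-1H-isochromen-1-one (CNP0481202.0)
Conditions: H2 (1 atm), 10% Pd/C, EtOAc, rt, stopped once debenzylation is complete
Reagents that add atoms: none
Why: Catalytic hydrogenolysis of the aryl benzyl ether, which should be much faster at one atmosphere and room temperature than cleavage of the benzylic methyl ether or saturation of the C3–C4 bond of the isocoumarin.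

**Compound list**

1 | methyl orsellinate (methyl 2,4-dihydroxy-6-methylbenzoate) | COC(=O)c1c(C)cc(O)cc1O | starting material
2 | methyl 4-(benzyloxy)-2-hydroxy-6-methylbenzoate | COC(=O)c1c(C)cc(OCc2ccccc2)cc1O | intermediate
3 | methyl 4-(benzyloxy)-2-methoxy-6-methylbenzoate | COC(=O)c1c(C)cc(OCc2ccccc2)cc1OC | intermediate
4 | methyl 4-(benzyloxy)-3-bromo-6-methoxy-2-methylbenzoate | COC(=O)c1c(C)c(Br)c(OCc2ccccc2)cc1OC | intermediate
5 | N-methoxy-N-methylacetamide | CC(=O)N(C)OC | starting material
6 | methyl 4-(benzyloxy)-3-bromo-6-methoxy-2-(2-oxopropyl)benzoate | COC(=O)c1c(CC(C)=O)c(Br)c(OCc2ccccc2)cc1OC | intermediate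
7 | 6-(benzyloxy)-5-bromo-8-methoxy-3-methyl-1H-isochromen-1-one | Cc1cc2c(Br)c(OCc3ccccc3)cc(OC)c2c(=O)o1 | intermediate
8 | 6-(benzyloxy)-8-methoxy-3-methyl-1-oxo-1H-isochromene-5-carbaldehyde | Cc1cc2c(C=O)c(OCc3ccccc3)cc(OC)c2c(=O)o1 | intermediate
9 | chloroacetaldehyde dimethyl acetal | COC(CCl)OC | starting material
10 | lithium methoxyacetylide (not isolated) | [Li]C#COC | intermediate
11 | 6-(benzyloxy)-5-[(1RS)-1-hydroxy-3-methoxyprop-2-yn-1-yl]-8-methoxy-3-methyl-1H-isochromen-1-one (racemic, one enantiomer drawn) | O[C@H](C#COC)c1c(OCc2ccccc2)cc(OC)c2c(=O)oc(C)cc12 | intermediate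
12 | propargyl bromide | C#CCBr | starting material
13 | 6-(benzyloxy)-8-methoxy-5-[(1RS)-3-methoxy-1-(prop-2-yn-1-yloxy)prop-2-yn-1-yl]-3-methyl-1H-isochromen-1-one (racemic, one enantiomer drawn) | C#CCO[C@H](C#COC)c1c(OCc2ccccc2)cc(OC)c2c(=O)oc(C)cc12 | intermediate
14 | ethynylboronic acid pinacol ester | C#CB1OC(C)(C)C(C)(C)O1 | starting material
15 | 6-(benzyloxy)-8-methoxy-5-[(1RS)-7-methoxy-5-(4,4,5,5-tetramethyl-1,3,2-dioxaborolan-2-yl)-1,3-dihydro-2-benzofuran-1-yl]-3-methyl-1H-isochromen-1-one (racemic, one enantiomer drawn) | COc1cc(B3OC(C)(C)C(C)(C)O3)cc2CO[C@@H](c3c(OCc4ccccc4)cc(OC)c4c(=O)oc(C)cc34)c12 | intermediate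
16 | 6-(benzyloxy)-5-{[2-(hydroxymethyl)-6-methoxy-4-(4,4,5,5-tetramethyl-1,3,2-dioxaborolan-2-yl)phenyl]methyl}-8-methoxy-3-methyl-1H-isochromen-1-one | COc1cc(B3OC(C)(C)C(C)(C)O3)cc(CO)c1Cc1c(OCc2ccccc2)cc(OC)c2c(=O)oc(C)cc12 | intermediate
17 | 6-(benzyloxy)-8-methoxy-5-{[2-methoxy-6-(methoxymethyl)-4-(4,4,5,5-tetramethyl-1,3,2-dioxaborolan-2-yl)phenyl]methyl}-3-methyl-1H-isochromen-1-one | COCc1cc(B3OC(C)(C)C(C)(C)O3)cc(OC)c1Cc1c(OCc2ccccc2)cc(OC)c2c(=O)oc(C)cc12 | intermediate
18 | 6-(benzyloxy)-5-{[4-hydroxy-2-methoxy-6-(methoxymethyl)phenyl]methyl}-8-methoxy-3-methyl-1H-isochromen-1-one | COCc1cc(O)cc(OC)c1Cc1c(OCc2ccccc2)cc(OC)c2c(=O)oc(C)cc12 | intermediate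
19 | 6-hydroxy-5-{[4-hydroxy-2-methoxy-6-(methoxymethyl)phenyl]methyl}-8-methoxy-3-methyl-1H-isochromen-1-one | COCc1cc(O)cc(OC)c1Cc1c(O)cc(OC)c2c(=O)oc(C)cc12 | target

**Totals and risks**

Total step count: 13. Longest linear sequence: 13 steps (compound 1 to compound 19).

Steps most likely to fail:

Step 9 (key step). The electron-rich methoxyalkyne end may hold the ruthenium as an unreactive alkoxy-stabilized metallacycle, the diyne may cyclotrimerize with itself, or the boryl alkyne may insert in the reverse sense and place boron ortho to the methoxy group. The fallback builds ring A by a Diels–Alder benzannulation; it sets out from aldehyde 8 and comes back to the route at phenol 18. 3-Methoxyprop-1-yne is deprotonated with n-BuLi in THF at −78 °C to lithium 3-methoxyprop-1-yn-1-ide F1, which should add to 8 and give the propargylic carbinol 6-(benzyloxy)-5-[(1RS)-1-hydroxy-4-methoxybut-2-yn-1-yl]-8-methoxy-3-methyl-1H-isochromen-1-one F2. MnO2 in CH2Cl2 should oxidize F2 to the ynone 6-(benzyloxy)-8-methoxy-5-(4-methoxybut-2-ynoyl)-3-methyl-1H-isochromen-1-one F3. Heating F3 in toluene with 1,1-dimethoxy-3-(trimethylsilyloxy)buta-1,3-diene (C=C(O[Si](C)(C)C)C=C(OC)OC) should give the cycloadduct 6-(benzyloxy)-5-{[6,6-dimethoxy-2-(methoxymethyl)-4-(trimethylsilyloxy)cyclohexa-1,4-dien-1-yl]carbonyl}-8-methoxy-3-methyl-1H-isochromen-1-one F4, which is not isolated. In this Diels–Alder reaction the ketene acetal carbon joins the acyl-bearing alkyne carbon and the diene CH2 joins the carbon that bears CH2OMe. Loss of methanol and, on dilute HCl work-up, of the silyl group should then give the benzophenone 6-(benzyloxy)-5-[4-hydroxy-2-methoxy-6-(methoxymethyl)benzoyl]-8-methoxy-3-methyl-1H-isochromen-1-one F5, in which the C2′ OMe is ortho and the C4′ OH para to the carbonyl. Ionic hydrogenation of the diaryl ketone (Et3SiH, CF3CO2H, CH2Cl2) should give the CH2 bridge, which is compound 18, and step 13 then follows.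

Step 7. The alkoxyalkynyl carbinol may rearrange to the unsaturated methyl ester (Meyer–Schuster rearrangement) on isolation, or the lithium methoxide formed with the acetylide may open the lactone. The fallback uses a benzotriazole-mediated ether synthesis that avoids carbinol 11; it sets out from aldehyde 8 and comes back to the route at diyne 13. Aldehyde 8 is condensed with prop-2-yn-1-ol and 1H-benzotriazole (p-TsOH cat., toluene, water removal) to the N,O-acetal 1-{(RS)-[6-(benzyloxy)-8-methoxy-3-methyl-1-oxo-1H-isochromen-5-yl](prop-2-yn-1-yloxy)methyl}-1H-benzotriazole F6. Methoxyethynylmagnesium bromide F7, made from distilled methoxyacetylene and EtMgBr in THF and used in 2.5 equiv to allow for the terminal alkyne proton, should displace benzotriazole at 0 °C to rt and give 13 directly.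

Step 6. Oxidative addition at the di-ortho-substituted, electron-rich bromide may be slow, and hydrodebromination by the palladium hydride may compete with CO insertion. The fallback goes through a vinyl group; it sets out from bromide 7 and comes back to the route at aldehyde 8. Stille coupling of 7 with tributyl(vinyl)stannane (Pd(PPh3)4, toluene, 100 °C) should give 6-(benzyloxy)-5-ethenyl-8-methoxy-3-methyl-1H-isochromen-1-one F8. Lemieux–Johnson cleavage (OsO4 cat., NaIO4, 2,6-lutidine, dioxane/H2O) of the terminal alkene, which is more accessible than the lactone-conjugated C3–C4 bond, should then give 8.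

**Further compounds**

F1 | step 9 | lithium 3-methoxyprop-1-yn-1-ide | [Li]C#CCOC
F2 | step 9 | 6-(benzyloxy)-5-[(1RS)-1-hydroxy-4-methoxybut-2-yn-1-yl]-8-methoxy-3-methyl-1H-isochromen-1-one (racemic, one enantiomer drawn) | COCC#C[C@H](O)c1c(OCc2ccccc2)cc(OC)c2c(=O)oc(C)cc12
F3 | step 9 | 6-(benzyloxy)-8-methoxy-5-(4-methoxybut-2-ynoyl)-3-methyl-1H-isochromen-1-one | COCC#CC(=O)c1c(OCc2ccccc2)cc(OC)c2c(=O)oc(C)cc12
F4 | step 9 | 6-(benzyloxy)-5-{[6,6-dimethoxy-2-(methoxymethyl)-4-(trimethylsilyloxy)cyclohexa-1,4-dien-1-yl]carbonyl}-8-methoxy-3-methyl-1H-isochromen-1-one | COCC1=C(C(=O)c2c(OCc3ccccc3)cc(OC)c3c(=O)oc(C)cc23)C(OC)(OC)C=C(O[Si](C)(C)C)C1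
F5 | step 9 | 6-(benzyloxy)-5-[4-hydroxy-2-methoxy-6-(methoxymethyl)benzoyl]-8-methoxy-3-methyl-1H-isochromen-1-one | COCc1cc(O)cc(OC)c1C(=O)c1c(OCc2ccccc2)cc(OC)c2c(=O)oc(C)cc12
F6 | step 7 | 1-{(RS)-[6-(benzyloxy)-8-methoxy-3-methyl-1-oxo-1H-isochromen-5-yl](prop-2-yn-1-yloxy)methyl}-1H-benzotriazole (racemic, one enantiomer drawn) | C#CCO[C@H](n1nnc2ccccc12)c1c(OCc2ccccc2)cc(OC)c2c(=O)oc(C)cc12
F7 | step 7 | methoxyethynylmagnesium bromide | COC#C[Mg]Br
F8 | step 6 | 6-(benzyloxy)-5-ethenyl-8-methoxy-3-methyl-1H-isochromen-1-one | C=Cc1c(OCc2ccccc2)cc(OC)c2c(=O)oc(C)cc12
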